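**Strategy.** Everything rests on cutting the C4–C4a bond of ring C. C4a is the only carbon of ring A that bears no oxygen, and it sits next to C8a, the carbon carrying O1. A bromine at C4a of a ring-A aryl ether therefore lets palladium join that aryl carbon to a pendant allyl group. One intramolecular Mizoroki–Heck reaction forms C4–C4a, closes the pyran ring (6-exo) and leaves an exocyclic methylene at C4 as a latent ketone, without touching C2. The precursor is the (S)-configured homoallyl ether of 2-bromo-3,4,5,6-tetramethoxyphenol with a 2-benzyloxy-6-methoxyphenyl group at the carbinol carbon, assembled by Mitsunobu inversion of the (R)-homoallylic alcohol.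

Key step: step 6

Remark: C2 of the target is (S) (O1 > C1′ > C3 > H). The sense of induction of (R)-TRIP, (R)-3,3′-bis(2,4,6-triisopropylphenyl)-1,1′-binaphthyl-2,2′-diyl hydrogen phosphate, is assumed to be the one it shows with simple aryl aldehydes (allyl transfer to the Re face). If the di-ortho-substituted aldehyde 7 responded oppositely, the (S)-acid would be used in step 4.

**Step 1**
Reactants: 1 1,2,3,4-tetramethoxybenzene
Product: 4 2,3,4,5-tetramethoxyphenol, via 5-lithio-1,2,3,4-tetramethoxybenzene 2 (not isolated), via dimethyl (2,3,4,5-tetramethoxyphenyl)boronate 3 (not isolated)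
Conditions: n-BuLi, TMEDA, THF, 0 °C; B(OMe)3, −78 °C → rt; 30% H2O2, AcOH, 0 °C → rt
Reagents that add atoms: hydrogen peroxide, OO
Why: Directed ortho-metalation at one of the two equivalent ring C–H positions (each flanked by a methoxy group), trapping as the boronate and oxidative boron-to-oxygen aryl migration (boronate oxidation) should place the hydroxyl on the carbon that becomes C8a.

**Step 2**
Reactants: 4 2,3,4,5-tetramethoxyphenol
Product: 5 2-bromo-3,4,5,6-tetramethoxyphenol
Conditions: NBS (1.0 equiv), CH2Cl2, −78 → 0 °C, dark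
Reagents that add atoms: N-bromosuccinimide, O=C1CCC(=O)N1Br
Why: Electrophilic aromatic bromination can only go to the single unsubstituted ring carbon, which is ortho to the hydroxyl and becomes C4a, and one equivalent of NBS at low temperature should limit oxidation of the electron-rich phenol.

**Step 3**
Reactants: 6 2-hydroxy-6-methoxybenzaldehyde
Product: 7 2-(benzyloxy)-6-methoxybenzaldehyde
Conditions: BnBr, K2CO3, DMF, 50 °C
Reagents that add atoms: benzyl bromide, BrCc1ccccc1
Why: Williamson etherification of the phenoxide with benzyl bromide masks the ring-B phenol for the Mitsunobu and palladium steps with a group that the final boron trichloride step removes.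

**Step 4**
Reactants: 7 2-(benzyloxy)-6-methoxybenzaldehyde; 8 allylboronic acid pinacol ester
Product: 10 (R)-1-[2-(benzyloxy)-6-methoxyphenyl]but-3-en-1-ol, via pinacol borate ester 9 (not isolated)
Conditions: (R)-TRIP (5 mol%), 4 Å MS, toluene, −30 °C; then aq NaHCO3
Reagents that add atoms: none
Why: Chiral-phosphoric-acid-catalysed allylboration through a closed chair transition state, in which the acid hydrogen-bonds to a boronate oxygen and steers allyl transfer to the Re face of the aldehyde, should set the carbinol centre as (R), and the borate ester is hydrolysed on work-up.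

**Step 5**
Reactants: 10 (R)-1-[2-(benzyloxy)-6-methoxyphenyl]but-3-en-1-ol; 5 2-bromo-3,4,5,6-tetramethoxyphenol
Product: 12 (S)-1-bromo-2-{[1-(2-benzyloxy-6-methoxyphenyl)but-3-en-1-yl]oxy}-3,4,5,6-tetramethoxybenzene, via alkoxyphosphonium phenoxide 11 (not isolated)
Conditions: PPh3, DIAD, toluene, −20 → 0 °C
Reagents that add atoms: none
Why: Mitsunobu etherification, in which the alcohol is activated as its alkoxyphosphonium ion and displaced by the phenoxide of 5 (acidified by the ortho bromine, with no free ring carbon for C-alkylation) in an SN2 step that inverts (R) to the (S) centre that becomes C2, toluene and low temperature being chosen to disfavour ionisation of the benzylic carbon.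

**Step 6**
Reactants: 12 (S)-1-bromo-2-{[1-(2-benzyloxy-6-methoxyphenyl)but-3-en-1-yl]oxy}-3,4,5,6-tetramethoxybenzene
Product: 13 (S)-2-[2-(benzyloxy)-6-methoxyphenyl]-5,6,7,8-tetramethoxy-4-methylenechroman
Conditions: Pd(OAc)2 (10 mol%), dppp (12 mol%), Ag2CO3 (2 equiv), toluene, 100 °C
Reagents that add atoms: none
Why: Zerovalent palladium, formed in situ from Pd(OAc)2 and the phosphine, inserts into the C4a–Br bond; Ag2CO3 strips bromide so that the cationic arylpalladium binds the terminal alkene, adds syn across it with the aryl carbon bonding to the internal alkene carbon (the future C4), and the resulting primary alkylpalladium loses the C4 hydrogen by syn β-hydride elimination to give the exocyclic C4=CH2. The closest known reaction type is the intramolecular Mizoroki–Heck cyclisation of ortho-haloaryl homoallyl ethers to 4-methylenechromans. Ring C (O1, C2, C3, C4, C4a, C8a) is closed in the 6-exo-trig mode. No stereocentre is created, and the existing (S) centre at C2 is a spectator because neither its C–O nor its C–H bond takes part and the medium contains no acid and generates no carbanion at C3. The step needs exo over 7-endo insertion, which the three-atom tether (O1, C2, C3) between arene and alkene secures, and it needs the double bond to stay exocyclic, which the silver salt secures by removing hydridopalladium bromide before it can re-add and move the alkene into the C3–C4 position. Site selectivity on ring A is not an issue since the only carbon–halogen bond in 12 is at C4a.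

**Step 7**
Reactants: 13 (S)-2-[2-(benzyloxy)-6-methoxyphenyl]-5,6,7,8-tetramethoxy-4-methylenechroman
Product: 15 (S)-2-[2-(benzyloxy)-6-methoxyphenyl]-5,6,7,8-tetramethoxychroman-4-one, via vicinal diol 14 (not isolated)
Conditions: OsO4 (2 mol%), NaIO4 (4 equiv), 2,6-lutidine, dioxane–H2O (3:1), rt
Reagents that add atoms: osmium tetroxide, O=[Os](=O)(=O)=O; sodium periodate, [Na+].[O-]I(=O)(=O)=O (terminal oxidant that re-forms OsO4)
Why: Lemieux–Johnson oxidation, in which osmylation of the only alkene and periodate glycol cleavage should give the C4 aryl ketone and formaldehyde, while the buffered, non-acidic medium leaves the electron-rich arenes, the benzyl ether and C2 untouched.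

**Step 8**
Reactants: 15 (S)-2-[2-(benzyloxy)-6-methoxyphenyl]-5,6,7,8-tetramethoxychroman-4-one
Product: 17 (S)-5-hydroxy-2-(2-hydroxy-6-methoxyphenyl)-6,7,8-trimethoxychroman-4-one, via bis(dichloroboryl) ether 16 (not isolated)
Conditions: BCl3 (5 equiv), C6HMe5 (3 equiv), CH2Cl2, −78 → 0 °C; then H2O
Reagents that add atoms: none
Why: Boron trichloride ether cleavage, in which the benzyl ether should fall at −78 °C with pentamethylbenzene trapping the benzyl cation, and on warming boron chelated between the C4 carbonyl and the C5 oxygen should deliver chloride to the C5 methyl only (peri-selective demethylation), the other four methyl ethers having no carbonyl partner and no bond to C2 being broken, so (S) is kept.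

**Compound list**

1 | 1,2,3,4-tetramethoxybenzene | COc1ccc(OC)c(OC)c1OC | starting material
2 | 5-lithio-1,2,3,4-tetramethoxybenzene (formed in situ) | [Li]c1cc(OC)c(OC)c(OC)c1OC | intermediate
3 | dimethyl (2,3,4,5-tetramethoxyphenyl)boronate (formed in situ) | COB(OC)c1cc(OC)c(OC)c(OC)c1OC | intermediate
4 | 2,3,4,5-tetramethoxyphenol | COc1cc(O)c(OC)c(OC)c1OC | intermediate
5 | 2-bromo-3,4,5,6-tetramethoxyphenol | Oc1c(Br)c(OC)c(OC)c(OC)c1OC | intermediate
6 | 2-hydroxy-6-methoxybenzaldehyde | COc1cccc(O)c1C=O | starting material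
7 | 2-(benzyloxy)-6-methoxybenzaldehyde | COc1cccc(OCc2ccccc2)c1C=O | intermediate
8 | allylboronic acid pinacol ester | C=CCB1OC(C)(C)C(C)(C)O1 | starting material
9 | 2-{[(R)-1-(2-benzyloxy-6-methoxyphenyl)but-3-en-1-yl]oxy}-4,4,5,5-tetramethyl-1,3,2-dioxaborolane (formed in situ) | COc1cccc(OCc2ccccc2)c1[C@@H](CC=C)OB1OC(C)(C)C(C)(C)O1 | intermediate
10 | (R)-1-[2-(benzyloxy)-6-methoxyphenyl]but-3-en-1-ol | COc1cccc(OCc2ccccc2)c1[C@@H](CC=C)O | intermediate
11 | {[(R)-1-(2-benzyloxy-6-methoxyphenyl)but-3-en-1-yl]oxy}triphenylphosphonium 2-bromo-3,4,5,6-tetramethoxyphenoxide (formed in situ) | COc1cccc(OCc2ccccc2)c1[C@@H](CC=C)O[P+](c1ccccc1)(c1ccccc1)c1ccccc1.[O-]c1c(Br)c(OC)c(OC)c(OC)c1OC | intermediate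
12 | (S)-1-bromo-2-{[1-(2-benzyloxy-6-methoxyphenyl)but-3-en-1-yl]oxy}-3,4,5,6-tetramethoxybenzene | COc1cccc(OCc2ccccc2)c1[C@H](CC=C)Oc1c(Br)c(OC)c(OC)c(OC)c1OC | intermediate
13 | (S)-2-[2-(benzyloxy)-6-methoxyphenyl]-5,6,7,8-tetramethoxy-4-methylenechroman | COc1cccc(OCc2ccccc2)c1[C@@H]1CC(=C)c2c(OC)c(OC)c(OC)c(OC)c2O1 | intermediate
14 | (2S)-2-[2-(benzyloxy)-6-methoxyphenyl]-4-(hydroxymethyl)-5,6,7,8-tetramethoxychroman-4-ol, both C4 epimers (formed in situ) | COc1cccc(OCc2ccccc2)c1[C@@H]1CC(O)(CO)c2c(OC)c(OC)c(OC)c(OC)c2O1 | intermediate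
15 | (S)-2-[2-(benzyloxy)-6-methoxyphenyl]-5,6,7,8-tetramethoxychroman-4-one | COc1cccc(OCc2ccccc2)c1[C@@H]1CC(=O)c2c(OC)c(OC)c(OC)c(OC)c2O1 | intermediate
16 | (S)-5-[(dichloroboranyl)oxy]-2-{2-[(dichloroboranyl)oxy]-6-methoxyphenyl}-6,7,8-trimethoxychroman-4-one (formed in situ) | COc1cccc(OB(Cl)Cl)c1[C@@H]1CC(=O)c2c(OB(Cl)Cl)c(OC)c(OC)c(OC)c2O1 | intermediate
17 | (S)-5-hydroxy-2-(2-hydroxy-6-methoxyphenyl)-6,7,8-trimethoxychroman-4-one | COc1cccc(O)c1[C@@H]1CC(=O)c2c(O)c(OC)c(OC)c(OC)c2O1 | target

**Step count.** Total: 8 steps. Longest linear sequence: 6 steps (steps 3, 4, 5, 6, 7, 8 from 6; the ring-A branch, steps 1 and 2, joins at step 5 and is equally long).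

**Steps most likely to fail**

1. Step 5. The alkoxyphosphonium ion sits on a benzylic carbon flanked by two ortho oxygen donors, so it may ionise instead of being displaced. That would erode the enantiomeric purity of C2 and divert material by elimination to the conjugated aryl diene. The displacement itself is slowed by the two ortho substituents on each partner. The fallback sets out from 7 and 1 and comes back at 12; it forms the aryl–oxygen bond instead of the alkyl–oxygen bond, so the carbinol centre is never a leaving-group carbon. Aldehyde 7 would be allylborated with 8 as in step 4 but with (S)-TRIP, giving through 2-{[(S)-1-(2-benzyloxy-6-methoxyphenyl)but-3-en-1-yl]oxy}-4,4,5,5-tetramethyl-1,3,2-dioxaborolane F1 the alcohol (S)-1-[2-(benzyloxy)-6-methoxyphenyl]but-3-en-1-ol F2. Arene 1 would be dibrominated (Br2, AcOH, rt) to 1,2-dibromo-3,4,5,6-tetramethoxybenzene F3, whose two bromines are equivalent. Ullmann-type mono-etherification of F2 with an excess of F3 (CuI, 3,4,7,8-tetramethyl-1,10-phenanthroline, Cs2CO3, toluene, 110 °C) should then give 12 with retention, the remaining bromine lying at C4a automatically.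

2. Step 6. Oxidative addition at a C–Br bond flanked by two alkoxy groups on an electron-rich ring may be slow, giving protodebromination instead. Any surviving hydridopalladium species may move the exocyclic double bond into ring C, or move the terminal alkene of unreacted 12 into an allylic position, and the ketone surrogate would be lost. The fallback sets out from 12 and comes back at 15; it makes the same C4–C4a bond by an aryllithium acylation. Lemieux–Johnson cleavage of the terminal alkene of 12 (OsO4 cat., NaIO4, 2,6-lutidine, dioxane–H2O) would give, through (4S)-4-[2-(benzyloxy)-6-methoxyphenyl]-4-(2-bromo-3,4,5,6-tetramethoxyphenoxy)butane-1,2-diol F4, the aldehyde (S)-3-[2-(benzyloxy)-6-methoxyphenyl]-3-(2-bromo-3,4,5,6-tetramethoxyphenoxy)propanal F5. Pinnick oxidation (NaClO2, NaH2PO4, 2-methyl-2-butene, t-BuOH–H2O) would give (S)-3-[2-(benzyloxy)-6-methoxyphenyl]-3-(2-bromo-3,4,5,6-tetramethoxyphenoxy)propanoic acid F6. Treatment with n-BuLi (2.2 equiv, THF, −100 °C) would form lithium (S)-3-[2-(benzyloxy)-6-methoxyphenyl]-3-(2-lithio-3,4,5,6-tetramethoxyphenoxy)propanoate F7 by deprotonation and bromine–lithium exchange. F7 should close onto the carboxylate carbon (Parham cyclisation) and give ketone 15 on aqueous work-up.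

3. Step 8. The Lewis acid may cleave more than the two intended ethers (the C6 or ring-B methyl ethers). It may also open ring C at the C2–O1 bond towards the chalcone, which on reclosure would scramble C2. Benzyl cation that escapes the scavenger may alkylate ring B. The fallback sets out from 15 and comes back at 17; it separates the two deprotections and removes the benzyl group without any Lewis acid. Hydrogenolysis (H2, palladium on carbon, EtOAc, rt) would give (S)-2-(2-hydroxy-6-methoxyphenyl)-5,6,7,8-tetramethoxychroman-4-one F8. Chelation-controlled removal of the C5 methyl with AlCl3 in MeCN at room temperature, followed by dilute aqueous acid work-up, should then give 17.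

**Further compounds**

F1 | step 5 | 2-{[(S)-1-(2-benzyloxy-6-methoxyphenyl)but-3-en-1-yl]oxy}-4,4,5,5-tetramethyl-1,3,2-dioxaborolane | COc1cccc(OCc2ccccc2)c1[C@H](CC=C)OB1OC(C)(C)C(C)(C)O1
F2 | step 5 | (S)-1-[2-(benzyloxy)-6-methoxyphenyl]but-3-en-1-ol | COc1cccc(OCc2ccccc2)c1[C@H](CC=C)O
F3 | step 5 | 1,2-dibromo-3,4,5,6-tetramethoxybenzene | COc1c(Br)c(Br)c(OC)c(OC)c1OC
F4 | step 6 | (4S)-4-[2-(benzyloxy)-6-methoxyphenyl]-4-(2-bromo-3,4,5,6-tetramethoxyphenoxy)butane-1,2-diol, both C2 epimers | COc1cccc(OCc2ccccc2)c1[C@H](CC(O)CO)Oc1c(Br)c(OC)c(OC)c(OC)c1OC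
F5 | step 6 | (S)-3-[2-(benzyloxy)-6-methoxyphenyl]-3-(2-bromo-3,4,5,6-tetramethoxyphenoxy)propanal | COc1cccc(OCc2ccccc2)c1[C@H](CC=O)Oc1c(Br)c(OC)c(OC)c(OC)c1OC
F6 | step 6 | (S)-3-[2-(benzyloxy)-6-methoxyphenyl]-3-(2-bromo-3,4,5,6-tetramethoxyphenoxy)propanoic acid | COc1cccc(OCc2ccccc2)c1[C@H](CC(=O)O)Oc1c(Br)c(OC)c(OC)c(OC)c1OC
F7 | step 6 | lithium (S)-3-[2-(benzyloxy)-6-methoxyphenyl]-3-(2-lithio-3,4,5,6-tetramethoxyphenoxy)propanoate | COc1cccc(OCc2ccccc2)c1[C@H](CC(=O)O[Li])Oc1c([Li])c(OC)c(OC)c(OC)c1OC
F8 | step 8 | (S)-2-(2-hydroxy-6-methoxyphenyl)-5,6,7,8-tetramethoxychroman-4-one | COc1cccc(O)c1[C@@H]1CC(=O)c2c(OC)c(OC)c(OC)c(OC)c2O1
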